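**Retrosynthetic overview**

1. Cembrane numbering is used throughout: C1 = isopropyl-bearing oxolane carbon, C2=C3 alkene, C4 carbinol, C6 ketone, C8 methyl-bearing methine, C11 formate carbon, C12 methyl-bearing oxolane carbon, C13/C14 the oxolane CH2 groups. The 14-membered carbocycle is cut at C2=C3 (intramolecular Julia–Kocienski olefination) and at C9–C10 (cross-metathesis, then reduction), giving west lactol 14 (C1, C2, C10–C14) and east sulfone 27 (C3–C9).
2. In the west half the oxolane is closed by the C1–C14 bond: the enolate of a temporary 1,4-dioxan-2-one (ring O–C2(=O)–C1–O–C12–C11) is C-alkylated by the 2-iodoethyl arm on C12 (step 8).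
3. Enabling feature: the two macrocycle branches C2 (on C1) and C11 (on C12) are cis across the oxolane C1–O–C12, and C11 carries an oxygen. With C2 at the carboxyl level, C2 and O–C11 can be laced into a six-membered lactone that already contains the C1–O–C12 ether; this makes C1–H acidic and lets the C13–C14 arm reach C1 from one face only.
4. Ring order: temporary dioxanone (step 3), then oxolane within a bridged lactone (step 8), then the carbocycle (step 21, which also opens the temporary ring).
5. Stereocentres: C11/C12 from Sharpless epoxidation and invertive titanium-mediated opening; C1 from the key step; C4 from (S)-2-methylglycidyl tosylate; C8 from iridium-catalysed allylic alkylation; C6 is carried as a carbinol and oxidised last.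

Key step: step 8

**West fragment (steps 1–9)**

Step 1
Reactants: 1 tert-butyl(but-3-yn-1-yloxy)dimethylsilane
Product: 3 (E)-5-[(tert-butyldimethylsilyl)oxy]-3-methylpent-2-en-1-ol, via alkenylalane 2 (not isolated)
Conditions: Me3Al, Cp2ZrCl2 (cat.), CH2Cl2, 0 °C to rt; then n-BuLi, THF, −78 °C; (CH2O)n, to rt
Reagents that add atoms: trimethylaluminium C[Al](C)C; paraformaldehyde (as formaldehyde) C=O
Why: Zirconium-catalysed carboalumination (Negishi) adds methyl and aluminium syn across the terminal alkyne with aluminium at the terminus, and trapping of the derived aluminate with formaldehyde keeps the E geometry.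

Step 2
Reactants: 3 (E)-allylic alcohol
Product: 4 [(2R,3R)-3-{2-[(tert-butyldimethylsilyl)oxy]ethyl}-3-methyloxiran-2-yl]methanol
Conditions: Ti(OiPr)4 (cat.), D-(−)-diethyl tartrate, t-BuOOH, 4 Å MS, CH2Cl2, −20 °C
Reagents that add atoms: tert-butyl hydroperoxide CC(C)(C)OO
Why: Sharpless asymmetric epoxidation of an E-3-methyl allylic alcohol; the D-tartrate should give the (2R,3R) epoxide, which fixes C11 (R, oxygen retained later) and the C12 configuration that step 3 inverts.

Step 3
Reactants: 4 epoxy alcohol; 5 methyl (S)-2-hydroxy-3-methylbutanoate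
Product: 7 (3S,5S,6R)-5-{2-[(tert-butyldimethylsilyl)oxy]ethyl}-6-(hydroxymethyl)-5-methyl-3-(propan-2-yl)-1,4-dioxan-2-one, via hydroxy ether ester 6 (not isolated)
Conditions: Ti(OiPr)4 (1.5 equiv, premixed with 5, i-PrOH removed), toluene, 50 °C; then PPTS (cat.), toluene, 80 °C
Reagents that add atoms: none
Why: Titanium-mediated C-3-selective opening of a 2,3-epoxy alcohol by a titanium-bound alcohol should attack the tertiary C12 with inversion (C12 becomes S, anti to the C11 oxygen), and the freed C11 hydroxyl then lactonises to the six-membered ring in preference to the seven-membered alternative through C10–OH; the C1 configuration is irrelevant because step 8 passes through the enolate.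

Step 4
Reactants: 7 dioxanone alcohol
Product: 8 (2S,3S,5S)-3-{2-[(tert-butyldimethylsilyl)oxy]ethyl}-3-methyl-6-oxo-5-(propan-2-yl)-1,4-dioxane-2-carbaldehyde
Conditions: Dess–Martin periodinane, CH2Cl2, 0 °C to rt
Reagents that add atoms: none
Why: Dess–Martin oxidation of the primary C10 alcohol under near-neutral conditions should leave the alpha stereocentre C11 intact (its descriptor changes only by priority).

Step 5
Reactants: 8 aldehyde
Product: 9 (3S,5S,6R)-5-{2-[(tert-butyldimethylsilyl)oxy]ethyl}-6-ethenyl-5-methyl-3-(propan-2-yl)-1,4-dioxan-2-one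
Conditions: Ph3PCH3Br, KHMDS, THF, −78 to 0 °C
Reagents that add atoms: methyltriphenylphosphonium bromide C[P+](c1ccccc1)(c1ccccc1)c1ccccc1.[Br-]
Why: Wittig methylenation; the aldehyde should react far faster than the lactone at low temperature, as with other alpha-oxygenated aldehydes.

Step 6
Reactants: 9 vinyl dioxanone silyl ether
Product: 10 (3S,5S,6R)-6-ethenyl-5-(2-hydroxyethyl)-5-methyl-3-(propan-2-yl)-1,4-dioxan-2-one
Conditions: HF·pyridine, pyridine, THF, 0 °C to rt
Reagents that add atoms: none
Why: Fluoride cleavage of the primary TBS ether under buffered conditions that a lactone tolerates.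

Step 7
Reactants: 10 primary alcohol
Product: 11 (3S,5S,6R)-6-ethenyl-5-(2-iodoethyl)-5-methyl-3-(propan-2-yl)-1,4-dioxan-2-one
Conditions: I2, PPh3, imidazole, CH2Cl2, 0 °C to rt
Reagents that add atoms: iodine II
Why: Appel-type iodination of an unhindered primary alcohol (the quaternary carbon is gamma to the reacting centre).

Step 8
Reactants: 11 iodoethyl dioxanone
Product: 13 (1S,4R,5S)-4-ethenyl-5-methyl-1-(propan-2-yl)-3,8-dioxabicyclo[3.2.1]octan-2-one, via potassium enolate 12 (not isolated)
Conditions: KHMDS (1.05 equiv), THF (0.01 M), −78 to −40 °C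
Reagents that add atoms: none
Why: KHMDS removes the C1 proton (alpha to the lactone carbonyl and the ether oxygen) to give planar enolate 12, whose C1 displaces iodide at C14 in an intramolecular SN2 reaction. The closest known reaction type is the intramolecular C-alkylation of ketone and lactone enolates that builds bridged bicyclo[3.2.1] skeletons. The oxolane (O, C1, C14, C13, C12) closes in the 5-exo-tet mode, which turns the dioxanone into the bridged bicyclic lactone. The new quaternary stereocentre C1 is controlled by the temporary lactone ring: the arm on C12 can reach only the enolate face on its own side, so C2 and C11 must end cis across the oxolane (1S), and both C1 epimers of 11 converge. The step needs C- over O-alkylation and substitution over E2 or ketene-forming fragmentation; O-alkylation would require a seven-membered ketene acetal, the iodide is primary, and low temperature and dilution should suppress elimination and intermolecular reaction.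

Step 9
Reactants: 13 bicyclic lactone
Product: 14 (1S,4R,5S)-4-ethenyl-5-methyl-1-(propan-2-yl)-3,8-dioxabicyclo[3.2.1]octan-2-ol (lactol; C2 epimers)
Conditions: DIBAL (1.1 equiv), CH2Cl2, −78 °C
Reagents that add atoms: none
Why: Partial reduction of a lactone to the lactol; the tetrahedral aluminate should be stable at −78 °C and the bridged hemiacetal is the masked C2 aldehyde.

**East fragment (steps 10–18)**

Step 10
Reactants: 15 methyl (E)-but-2-en-1-yl carbonate; 16 dimethyl malonate
Product: 17 dimethyl 2-[(2S)-but-3-en-2-yl]propanedioate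
Conditions: [Ir(cod)Cl]2 (2 mol%), BINOL-derived N,N-bis(1-phenylethyl)phosphoramidite (4 mol%; enantiomer chosen to give the S product), TBD (cat.), THF, rt
Reagents that add atoms: none
Why: Iridium-catalysed asymmetric allylic alkylation should give the branched product and sets the C8 stereocentre under ligand control.

Step 11
Reactants: 17 branched malonate
Product: 18 methyl (3R)-3-methylpent-4-enoate
Conditions: LiCl, H2O, DMSO, 150 °C
Reagents that add atoms: none
Why: Krapcho dealkoxycarbonylation removes one ester without touching the beta stereocentre (descriptor changes only by priority).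

Step 12
Reactants: 18 ester
Product: 19 (3R)-3-methylpent-4-enal
Conditions: DIBAL (1.05 equiv), CH2Cl2, −78 °C; used crude (volatile)
Reagents that add atoms: none
Why: Partial reduction of a methyl ester to the aldehyde at low temperature.

Step 13
Reactants: 19 aldehyde
Product: 20 2-[(2R)-2-methylbut-3-en-1-yl]-1,3-dithiane
Conditions: propane-1,3-dithiol, BF3·OEt2 (cat.), CH2Cl2, 0 °C
Reagents that add atoms: propane-1,3-dithiol SCCCS
Why: Lewis-acid dithioacetalisation turns C6 into an acyl-anion equivalent (Corey–Seebach).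

Step 14
Reactants: 20 dithiane; 21 [(2S)-2-methyloxiran-2-yl]methyl 4-methylbenzenesulfonate
Product: 23 (2S)-2-methyl-1-{2-[(2R)-2-methylbut-3-en-1-yl]-1,3-dithian-2-yl}-3-[(1-phenyl-1H-tetrazol-5-yl)sulfanyl]propan-2-ol, via epoxide 22 (not isolated)
Conditions: n-BuLi, THF, −25 °C; 21, −78 to 0 °C; then 1-phenyl-1H-tetrazole-5-thiol, Et3N, DMF, 50 °C
Reagents that add atoms: 1-phenyl-1H-tetrazole-5-thiol Sc1nnnn1-c1ccccc1
Why: Corey–Seebach alkylation in which the lithiated dithiane opens the epoxide at its CH2 (C5), the alkoxide closes a new epoxide by displacing tosylate, and the thiolate opens that at CH2 (C3); no bond to C4 is broken, so the (S)-tosylate delivers C4 (S).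

Step 15
Reactants: 23 hydroxy dithiane
Product: 24 (2S,6R)-2-hydroxy-2,6-dimethyl-1-[(1-phenyl-1H-tetrazol-5-yl)sulfanyl]oct-7-en-4-one
Conditions: MeI, CaCO3, MeCN–H2O (9:1), 45 °C
Reagents that add atoms: water O
Why: Alkylative dithiane hydrolysis; the dithiane sulfur should be methylated in preference to the electron-poor tetrazolyl sulfide, and the buffered medium should spare the tertiary aldol.

Step 16
Reactants: 24 hydroxy ketone
Product: 25 (2S,6R)-2,6-dimethyl-1-[(1-phenyl-1H-tetrazol-5-yl)sulfanyl]oct-7-ene-2,4-diol (both epimers at the new carbinol, target C6)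
Conditions: NaBH4, MeOH, 0 °C
Reagents that add atoms: none
Why: Borohydride reduction masks the C6 ketone as a carbinol; its configuration is immaterial because step 24 re-oxidises it.

Step 17
Reactants: 25 1,3-diol
Product: 26 di-tert-butylsilylene acetal of 25 (2,2-di-tert-butyl-1,3,2-dioxasilinane carrying C4 methyl, C4 CH2S-tetrazolyl and C6 (2R)-2-methylbut-3-enyl)
Conditions: t-Bu2Si(OTf)2, 2,6-lutidine, CH2Cl2, 0 °C to rt
Reagents that add atoms: di-tert-butylsilyl bis(trifluoromethanesulfonate) CC(C)(C)[Si](OS(=O)(=O)C(F)(F)F)(OS(=O)(=O)C(F)(F)F)C(C)(C)C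
Why: Silylene protection of a 1,3-diol as a six-membered acetal that is stable to base and oxidants and is removed by fluoride.

Step 18
Reactants: 26 sulfide
Product: 27 sulfone (26 with the sulfide oxidised to SO2)
Conditions: (NH4)6Mo7O24·4H2O (cat.), 30% H2O2, EtOH, 0 °C to rt
Reagents that add atoms: hydrogen peroxide OO
Why: Molybdate-catalysed oxidation of the tetrazolyl sulfide to the Julia–Kocienski sulfone, which should not epoxidise a terminal alkene.

**Union and endgame (steps 19–24)**

Step 19
Reactants: 14 lactol; 27 sulfone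
Product: 28 cross-metathesis product (lactol and sulfone joined by a C9=C10 alkene, E/Z mixture)
Conditions: second-generation Grubbs catalyst (10 mol%), 27 (2 equiv), CH2Cl2, 40 °C
Reagents that add atoms: none
Why: Olefin cross-metathesis between an alpha-branched terminal alkene and a slowly dimerising allylic-oxygenated vinyl group; neither partner has a second alkene, so no ring-closing side path exists at this stage.

Step 20
Reactants: 28 alkene
Product: 29 saturated lactol sulfone (C9–C10 single bond)
Conditions: 2-nitrobenzenesulfonyl hydrazide, Et3N, CH2Cl2, rt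
Reagents that add atoms: none
Why: Diimide reduction of the only C=C bond; it avoids hydrogenolysis of the allylic C11–O bond and leaves sulfone and lactol untouched.

Step 21
Reactants: 29 lactol sulfone
Product: 30 macrocyclic alcohol (14-membered carbocycle, 2E alkene, free C11–OH, C4/C6 silylene)
Conditions: KHMDS (2.5 equiv), THF (1 mM), −78 °C to rt
Reagents that add atoms: none
Why: Intramolecular Julia–Kocienski olefination: base opens the lactolate to the C2 aldehyde and the C3 sulfonyl carbanion adds, rearranges (Smiles) and eliminates to the E alkene expected for an alpha-quaternary aldehyde, closing the carbocycle under high dilution.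

Step 22
Reactants: 30 macrocyclic alcohol
Product: 31 C11 formate
Conditions: acetic formic anhydride, pyridine, DMAP (cat.), CH2Cl2, 0 °C
Reagents that add atoms: acetic formic anhydride CC(=O)OC=O
Why: Formyl transfer from the mixed anhydride to the only free hydroxyl (the formyl carbonyl is the more electrophilic one).

Step 23
Reactants: 31 silylene formate
Product: 32 C4,C6-diol formate (C6 epimers)
Conditions: HF·pyridine, pyridine, THF, 0 °C to rt
Reagents that add atoms: none
Why: Fluoride cleavage of the silylene under buffered conditions that should spare the formate and the tertiary allylic alcohol.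

Step 24
Reactants: 32 diol
Product: 33 target, (1S,2E,4S,8S,11R,12S)-1,12-epoxy-4-hydroxy-6-oxocembr-2-en-11-yl formate
Conditions: Dess–Martin periodinane, CH2Cl2, 0 °C to rt
Reagents that add atoms: none
Why: Dess–Martin oxidation of the secondary C6 alcohol; the tertiary C4 alcohol cannot be oxidised and the neutral conditions should avoid retro-aldol cleavage and formate loss.

**Compound list**

1 | tert-butyl(but-3-yn-1-yloxy)dimethylsilane | C#CCCO[Si](C)(C)C(C)(C)C | starting material
2 | [(E)-4-(tert-butyldimethylsilyloxy)-2-methylbut-1-enyl]dimethylaluminium | C[Al](C)/C=C(\C)CCO[Si](C)(C)C(C)(C)C | intermediate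
3 | (E)-5-[(tert-butyldimethylsilyl)oxy]-3-methylpent-2-en-1-ol | OC/C=C(\C)CCO[Si](C)(C)C(C)(C)C | intermediate
4 | [(2R,3R)-3-{2-[(tert-butyldimethylsilyl)oxy]ethyl}-3-methyloxiran-2-yl]methanol | OC[C@H]1O[C@]1(C)CCO[Si](C)(C)C(C)(C)C | intermediate
5 | methyl (S)-2-hydroxy-3-methylbutanoate | COC(=O)[C@@H](O)C(C)C | starting material
6 | methyl (2S)-2-{[(2R,3S)-1,2-dihydroxy-3-methyl-5-(tert-butyldimethylsilyloxy)pentan-3-yl]oxy}-3-methylbutanoate | COC(=O)[C@H](C(C)C)O[C@@](C)(CCO[Si](C)(C)C(C)(C)C)[C@H](O)CO | intermediate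
7 | (3S,5S,6R)-5-{2-[(tert-butyldimethylsilyl)oxy]ethyl}-6-(hydroxymethyl)-5-methyl-3-(propan-2-yl)-1,4-dioxan-2-one | CC(C)[C@H]1C(=O)O[C@H](CO)[C@](C)(CCO[Si](C)(C)C(C)(C)C)O1 | intermediate
8 | (2S,3S,5S)-3-{2-[(tert-butyldimethylsilyl)oxy]ethyl}-3-methyl-6-oxo-5-(propan-2-yl)-1,4-dioxane-2-carbaldehyde | CC(C)[C@H]1C(=O)O[C@H](C=O)[C@](C)(CCO[Si](C)(C)C(C)(C)C)O1 | intermediate
9 | (3S,5S,6R)-5-{2-[(tert-butyldimethylsilyl)oxy]ethyl}-6-ethenyl-5-methyl-3-(propan-2-yl)-1,4-dioxan-2-one | CC(C)[C@H]1C(=O)O[C@H](C=C)[C@](C)(CCO[Si](C)(C)C(C)(C)C)O1 | intermediate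
10 | (3S,5S,6R)-6-ethenyl-5-(2-hydroxyethyl)-5-methyl-3-(propan-2-yl)-1,4-dioxan-2-one | CC(C)[C@H]1C(=O)O[C@H](C=C)[C@](C)(CCO)O1 | intermediate
11 | (3S,5S,6R)-6-ethenyl-5-(2-iodoethyl)-5-methyl-3-(propan-2-yl)-1,4-dioxan-2-one | CC(C)[C@H]1C(=O)O[C@H](C=C)[C@](C)(CCI)O1 | intermediate
12 | potassium enolate of 11 | CC(C)C1=C([O-])O[C@H](C=C)[C@](C)(CCI)O1.[K+] | intermediate
13 | (1S,4R,5S)-4-ethenyl-5-methyl-1-(propan-2-yl)-3,8-dioxabicyclo[3.2.1]octan-2-one | CC(C)[C@]12C(=O)O[C@H](C=C)[C@](C)(CC1)O2 | intermediate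
14 | (1S,4R,5S)-4-ethenyl-5-methyl-1-(propan-2-yl)-3,8-dioxabicyclo[3.2.1]octan-2-ol (C2 epimers) | CC(C)[C@]12C(O)O[C@H](C=C)[C@](C)(CC1)O2 | intermediate
15 | methyl (E)-but-2-en-1-yl carbonate | C/C=C/COC(=O)OC | starting material
16 | dimethyl malonate | COC(=O)CC(=O)OC | starting material
17 | dimethyl 2-[(2S)-but-3-en-2-yl]propanedioate | C=C[C@H](C)C(C(=O)OC)C(=O)OC | intermediate
18 | methyl (3R)-3-methylpent-4-enoate | C=C[C@H](C)CC(=O)OC | intermediate
19 | (3R)-3-methylpent-4-enal | C=C[C@H](C)CC=O | intermediate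
20 | 2-[(2R)-2-methylbut-3-en-1-yl]-1,3-dithiane | C=C[C@H](C)CC1SCCCS1 | intermediate
21 | [(2S)-2-methyloxiran-2-yl]methyl 4-methylbenzenesulfonate | Cc1ccc(cc1)S(=O)(=O)OC[C@]1(C)CO1 | starting material
22 | 2-[(2R)-2-methylbut-3-en-1-yl]-2-{[(2S)-2-methyloxiran-2-yl]methyl}-1,3-dithiane | C=C[C@H](C)CC1(SCCCS1)C[C@@]2(C)CO2 | intermediate
23 | (2S)-2-methyl-1-{2-[(2R)-2-methylbut-3-en-1-yl]-1,3-dithian-2-yl}-3-[(1-phenyl-1H-tetrazol-5-yl)sulfanyl]propan-2-ol | C=C[C@H](C)CC1(SCCCS1)C[C@](C)(O)CSc2nnnn2-c2ccccc2 | intermediate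
24 | (2S,6R)-2-hydroxy-2,6-dimethyl-1-[(1-phenyl-1H-tetrazol-5-yl)sulfanyl]oct-7-en-4-one | C=C[C@H](C)CC(=O)C[C@](C)(O)CSc1nnnn1-c1ccccc1 | intermediate
25 | (2S,6R)-2,6-dimethyl-1-[(1-phenyl-1H-tetrazol-5-yl)sulfanyl]oct-7-ene-2,4-diol (C4 epimers) | C=C[C@H](C)CC(O)C[C@](C)(O)CSc1nnnn1-c1ccccc1 | intermediate
26 | (4S)-2,2-di-tert-butyl-4-methyl-6-[(2R)-2-methylbut-3-en-1-yl]-4-{[(1-phenyl-1H-tetrazol-5-yl)sulfanyl]methyl}-1,3,2-dioxasilinane (C6 epimers) | C=C[C@H](C)CC1C[C@@](C)(CSc2nnnn2-c2ccccc2)O[Si](C(C)(C)C)(C(C)(C)C)O1 | intermediate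
27 | sulfone of 26: (4S)-2,2-di-tert-butyl-4-methyl-6-[(2R)-2-methylbut-3-en-1-yl]-4-{[(1-phenyl-1H-tetrazol-5-yl)sulfonyl]methyl}-1,3,2-dioxasilinane | C=C[C@H](C)CC1C[C@@](C)(CS(=O)(=O)c2nnnn2-c2ccccc2)O[Si](C(C)(C)C)(C(C)(C)C)O1 | intermediate
28 | cross-metathesis product: lactol 14 joined through C10=C9 to the C8 methine of sulfone 27 (E/Z) | CC(C)[C@]12C(O)O[C@H](C=C[C@H](C)CC3C[C@@](C)(CS(=O)(=O)c4nnnn4-c4ccccc4)O[Si](C(C)(C)C)(C(C)(C)C)O3)[C@](C)(CC1)O2 | intermediate
29 | 9,10-dihydro derivative of 28 | CC(C)[C@]12C(O)O[C@H](CC[C@H](C)CC3C[C@@](C)(CS(=O)(=O)c4nnnn4-c4ccccc4)O[Si](C(C)(C)C)(C(C)(C)C)O3)[C@](C)(CC1)O2 | intermediate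
30 | macrocyclic alcohol: (1S,2E,4S,8S,11R,12S)-1,12-epoxycembr-2-ene-4,6,11-triol 4,6-O-di-tert-butylsilylene acetal (C6 epimers) | CC(C)[C@]12/C=C/[C@]3(C)CC(C[C@@H](C)CC[C@@H](O)[C@](C)(CC1)O2)O[Si](C(C)(C)C)(C(C)(C)C)O3 | intermediate
31 | 11-O-formate of 30 | CC(C)[C@]12/C=C/[C@]3(C)CC(C[C@@H](C)CC[C@@H](OC=O)[C@](C)(CC1)O2)O[Si](C(C)(C)C)(C(C)(C)C)O3 | intermediate
32 | (1S,2E,4S,8S,11R,12S)-1,12-epoxy-4,6-dihydroxycembr-2-en-11-yl formate (C6 epimers) | CC(C)[C@]12/C=C/[C@@](C)(O)CC(O)C[C@@H](C)CC[C@@H](OC=O)[C@](C)(CC1)O2 | intermediate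
33 | (1S,2E,4S,8S,11R,12S)-1,12-epoxy-4-hydroxy-6-oxocembr-2-en-11-yl formate | CC(C)[C@]12/C=C/[C@@](C)(O)CC(=O)C[C@@H](C)CC[C@@H](OC=O)[C@](C)(CC1)O2 | target

**Step count and risks**

Total step count: 24. Longest linear sequence: 15 steps (steps 1–9 then 19–24; the east branch, steps 10–18 then 19–24, is equally long).

Steps most likely to fail:

1. Step 21 (intramolecular Julia–Kocienski olefination). The bridged lactolate may release the aldehyde too slowly, so that the sulfonyl carbanion is lost by beta-elimination of the silyloxy group or by self-condensation, or the open chain oligomerises. The fallback sets out from lactone 13 and comes back at 30; it presents a free aldehyde instead of a lactol. Lactone 13 would be opened with MeNHOMe·HCl and i-PrMgCl to the hydroxy Weinreb amide F1, and the C11 hydroxyl silylated (TESCl, imidazole) to the TES ether F2. Cross-metathesis with 27 would give the coupled alkene F3, and diimide reduction the saturated amide F4. DIBAL would then give the aldehyde sulfone F5, and KHMDS at high dilution the TES-protected macrocycle F6. PPTS in MeOH should remove the secondary TES group selectively and return 30.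

2. Step 3 (titanium-mediated epoxide opening by the hydroxy ester). The hindered secondary hydroxy ester may transfer too slowly, so that isopropoxide transfer, Payne rearrangement or opening with partial retention at the tertiary carbon competes. The fallback sets out from 4 and comes back at 7; it builds the tertiary ether by carbenoid O–H insertion. Epoxy alcohol 4 would be opened at C12 with benzoic acid and Ti(OiPr)4 (the standard carboxylic-acid version) to the tertiary benzoate diol F7, which is converted at once (2,2-dimethoxypropane, PPTS) into the acetonide F8. DIBAL would remove the benzoate to give the tertiary alcohol F9. Rh2(OAc)4-catalysed O–H insertion with methyl 2-diazo-3-methylbutanoate would give the ether ester F10. Acetonide cleavage (CeCl3·7H2O, oxalic acid, MeCN) and lactonisation (PPTS, toluene) would give 7 together with its C1 epimer, both of which converge in step 8.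

3. Step 14 (three-component epoxide relay). Direct displacement of the tosylate instead of epoxide opening would deliver the C4 epimer and erode diastereomeric purity, and the intermediate epoxide could be opened a second time by the dithiane anion. The fallback sets out from 20 and comes back at 23; the sulfur is installed first, so only one electrophilic site remains. (R)-2-Methylglycidol would be converted by a Mitsunobu reaction (1-phenyl-1H-tetrazole-5-thiol, PPh3, DIAD) into the sulfide epoxide F11, which lithiated 20 would open at the unsubstituted carbon (BF3·OEt2, THF, −78 °C) to give 23 directly.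

**Further compounds**

F1 | step 21 | (2S,5S)-5-[(1R)-1-hydroxyprop-2-en-1-yl]-N-methoxy-N,5-dimethyl-2-(propan-2-yl)oxolane-2-carboxamide | CC(C)[C@@]1(CC[C@](C)(O1)[C@H](O)C=C)C(=O)N(C)OC
F2 | step 21 | triethylsilyl ether of F1 | CC(C)[C@@]1(CC[C@](C)(O1)[C@H](O[Si](CC)(CC)CC)C=C)C(=O)N(C)OC
F3 | step 21 | cross-metathesis product of F2 and 27 (C9=C10 alkene, E/Z) | CC(C)[C@@]1(CC[C@](C)(O1)[C@H](O[Si](CC)(CC)CC)C=C[C@H](C)CC2C[C@@](C)(CS(=O)(=O)c3nnnn3-c3ccccc3)O[Si](C(C)(C)C)(C(C)(C)C)O2)C(=O)N(C)OC
F4 | step 21 | 9,10-dihydro derivative of F3 | CC(C)[C@@]1(CC[C@](C)(O1)[C@H](O[Si](CC)(CC)CC)CC[C@H](C)CC2C[C@@](C)(CS(=O)(=O)c3nnnn3-c3ccccc3)O[Si](C(C)(C)C)(C(C)(C)C)O2)C(=O)N(C)OC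
F5 | step 21 | aldehyde from F4 (C2 carbaldehyde on the oxolane) | CC(C)[C@@]1(CC[C@](C)(O1)[C@H](O[Si](CC)(CC)CC)CC[C@H](C)CC2C[C@@](C)(CS(=O)(=O)c3nnnn3-c3ccccc3)O[Si](C(C)(C)C)(C(C)(C)C)O2)C=O
F6 | step 21 | 11-O-triethylsilyl ether of 30 | CC(C)[C@]12/C=C/[C@]3(C)CC(C[C@@H](C)CC[C@@H](O[Si](CC)(CC)CC)[C@](C)(CC1)O2)O[Si](C(C)(C)C)(C(C)(C)C)O3
F7 | step 3 | (2R,3S)-1,2-dihydroxy-3-methyl-5-(tert-butyldimethylsilyloxy)pentan-3-yl benzoate | OC[C@@H](O)[C@](C)(CCO[Si](C)(C)C(C)(C)C)OC(=O)c1ccccc1
F8 | step 3 | 1,2-O-isopropylidene derivative of F7 | CC1(C)OC[C@@H](O1)[C@](C)(CCO[Si](C)(C)C(C)(C)C)OC(=O)c1ccccc1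
F9 | step 3 | (2S)-4-(tert-butyldimethylsilyloxy)-2-[(4R)-2,2-dimethyl-1,3-dioxolan-4-yl]butan-2-ol | CC1(C)OC[C@@H](O1)[C@@](C)(O)CCO[Si](C)(C)C(C)(C)C
F10 | step 3 | methyl 2-{[(2S)-4-(tert-butyldimethylsilyloxy)-2-[(4R)-2,2-dimethyl-1,3-dioxolan-4-yl]butan-2-yl]oxy}-3-methylbutanoate (C2 epimers) | CC1(C)OC[C@@H](O1)[C@@](C)(OC(C(C)C)C(=O)OC)CCO[Si](C)(C)C(C)(C)C
F11 | step 14 | 5-({[(2S)-2-methyloxiran-2-yl]methyl}sulfanyl)-1-phenyl-1H-tetrazole | C[C@@]1(CSc2nnnn2-c2ccccc2)CO1
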